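The runs come from a simulation for substances that don't exist, noise included.

The flask is read at 10 min, later than the end of its 2.0 min feed, so the question is what the coupling partner still allows by then.

| flask | starting material | coupling partner | remark | time |
|---|---|---|---|---|
| beta | 10 mM (fed, over 2.0 min) | 18 mM | the very flask that is asked about, followed so far; the fed solution adds 0.20 times the starting volume |  |
| flask | 10 mM (fed, over 2.0 min) | 18.0 mM | the fed solution adds 0.20 times the starting volume | 10 min |

- beta (time / min: double product / %, first product / %): 0.250: 1.2, 1.9; 0.500: 4.4, 9.3; 1.33: 20.0, 18.7; 3.00: 31.1, 26.7

(readings scatter by 1 percentage point)

- charges are per starting volume, the dose included; the dosed solution carries all of it
- the numbers in the tables scatter by 1 percentage point (one standard deviation)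
- candidate steps: coupling partner + triple product -> tetra adduct; coupling partner + first product -> double product; starting material + coupling partner -> first product; coupling partner + double product -> triple product
- the reaction counts as stopped when no species that holds the starting material changes by six tenths of a point or more over the second half of the time
- percentages count the whole charge, also what has not yet gone in

1. which holds at 10 min: what has brought the reaction to rest, or that it has not come to rest (it is still moving / forward and back rates have come level / the coupling partner has run out first / all of the starting material has reacted)
2. how much double product there is at 10 min, in percent of the starting material charged
3. how much first product there is at 10 min, in percent of the starting material charged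
4. amount of double product if the flask were left three thousand times as long, in percent of the starting material charged

I reckon with the partner budget, the coupling partner charged per starting material charged, 1.80. Each candidate step spends one coupling partner, so first product holds one, double product two, triple product 3 and tetra adduct 4. The budget is below the 4 that full conversion to tetra adduct needs, which makes the coupling partner the limiting reagent.

In the first instants, at 0.250 min, 12.5% of the dose is in and the products are barely readable. At 0.500 min the first coupling leads, with first product above double product. By 1.33 min the second coupling has drawn level within the scatter.

At 3.00 min, with the feed over, the readings of these two products account for 0.889 couplings per starting material charged, which leaves 0.911 of the budget. The unread 42.2% of the charge would need a mean of 2.16 couplings to take up that remainder, which it can hold. At the mean pace of these two products so far, 0.296 min⁻¹, the budget would last 6.07 min from the start, less than the reading time. So I expect this flask to stop with the coupling partner gone and double product above its last reading.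

The forecast says it is still moving, with 36% double product, 27% first product and 37% double product if left far longer. Its ground for the verdict is that “from 5 to 10 min species still shift by more than 0.6 points”. Here my reckoning and the forecast part.

The flask ends otherwise than the forecast: the coupling partner has run out first, with 0.0075% of the charged coupling partner remaining at 10.0 min, and it holds 34.3% double product, 23.8% first product and 34.3% double product if left far longer. Counting each product by its couplings at that time gives 1.80, the budget again, while 16.9% of the starting material stands unreacted.

    coupling partner + triple product → tetra adduct (k = 2.30 L mol⁻¹ s⁻¹)
    coupling partner + first product → double product (k = 3.10 L mol⁻¹ s⁻¹)
    starting material + coupling partner → first product (k = 3.20 L mol⁻¹ s⁻¹)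
    coupling partner + double product → triple product (k = 1.30 L mol⁻¹ s⁻¹)

The same flask with 11 mM of coupling partner has a budget of 1.10, so I expect it to stop with more starting material unreacted. It stops with 35.7% starting material, 25.0% double product and 30.4% first product, and its couplings count to 1.10.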